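**Plan**
- Retrosynthesis: after removal of the protecting groups, ring C of unit 2 (the 4-hydroxyphenyl flavone) is cut at O1''–C2'' and C4''–C4a'', and ring C of unit 1 (the 4-methoxyphenyl flavone) at O1–C2 and C4–C4a. Each cut leads back to a phenol, formaldehyde and an arylacetylene.
- Ring A of unit 1 is then cut at C8–C8a and C6–C7 into an aryl siloxyalkyne and 3-ethoxycyclobutenone. The C8–C6'' biaryl bond is never cut: it is the aryl–alkyne bond, whose carbon was the formyl carbon of 2,4,6-trihydroxybenzaldehyde.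
- Enabling feature: in ring A of unit 1 the aryl-bearing C8 lies between the oxygenated C7 and C8a, with a third oxygen at C5. This 2-aryl-1,3,5-trioxygenated benzene is what an aryl ynol silyl ether and a (1-alkoxyvinyl)ketene assemble, and the three oxygens emerge distinct (OH, OSi, OEt).
- Forward order: ring A of unit 2 (from the starting aldehyde), siloxyalkyne, ring A of unit 1 (benzannulation), ring C of unit 1, ring C of unit 2, deprotection.
- Stereochemistry: the target has no stereocentre. The hindered C8–C6'' axis is not controlled.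

Key step: step 5

Assumption: the target is drawn without a configuration for the C8–C6'' axis, so the racemic compound is the goal. The carbinol centres made in steps 7 and 12 are removed by oxidation.

**Route**

Step 1
Reactants: 1 2,4,6-trihydroxybenzaldehyde
Product: 2 2,6-dihydroxy-4-(methoxymethoxy)benzaldehyde
Conditions: MOMCl (1.05 equiv), i-Pr2NEt, THF, 0 °C
Reagents that add atoms: chloromethyl methyl ether, COCCl
Why: Williamson-type O-alkylation in which the 4-OH, para to the formyl group, is the most acidic hydroxyl and the only one not held in a hydrogen bond to the aldehyde, so one equivalent of the chloromethyl ether under a weak amine base should react there first.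

Step 2
Reactants: 2 2,6-dihydroxy-4-(methoxymethoxy)benzaldehyde
Product: 3 2,6-bis(benzyloxy)-4-(methoxymethoxy)benzaldehyde
Conditions: BnBr (2.5 equiv), K2CO3, DMF, 60 °C
Reagents that add atoms: benzyl bromide, BrCc1ccccc1
Why: Williamson etherification under K2CO3 in DMF is the standard way to benzylate both chelated hydroxyls of a 2,6-dihydroxybenzaldehyde, and the acetal and aldehyde are inert to it.

Step 3
Reactants: 3 2,6-bis(benzyloxy)-4-(methoxymethoxy)benzaldehyde
Product: 4 1,3-bis(benzyloxy)-2-(2,2-dibromoethenyl)-5-(methoxymethoxy)benzene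
Conditions: CBr4, PPh3, Et3N, CH2Cl2, 0 °C
Reagents that add atoms: carbon tetrabromide, BrC(Br)(Br)Br
Why: Ramirez dibromo-olefination (first stage of the Corey–Fuchs sequence) is reliable for hindered, electron-rich benzaldehydes, and Et3N buffers the acid that could otherwise open the MOM acetal.

Step 4
Reactants: 4 1,3-bis(benzyloxy)-2-(2,2-dibromoethenyl)-5-(methoxymethoxy)benzene
Product: 7 {[2,6-bis(benzyloxy)-4-(methoxymethoxy)phenyl]ethynyloxy}tri(propan-2-yl)silane, via lithium arylethynide 5 (not isolated), via lithium arylynolate 6 (not isolated)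
Conditions: n-BuLi (2.05 equiv), THF, −78 → 0 °C; LiOOC(CH3)3 (from t-BuOOH and LiN(SiMe3)2, THF, −78 °C), −78 → 0 °C; i-Pr3SiOSO2CF3, −78 → 0 °C
Reagents that add atoms: lithium tert-butyl peroxide (from tert-butyl hydroperoxide), [Li+].[O-]OC(C)(C)C; triisopropylsilyl trifluoromethanesulfonate, CC(C)[Si](OS(=O)(=O)C(F)(F)F)(C(C)C)C(C)C
Why: Corey–Fuchs bromine–lithium exchange and elimination give the lithium acetylide, its unhindered terminal carbon attacks the O–O bond of the peroxide (Julia oxidation of acetylides to ynolates), and the bulky silyl triflate silylates the ynolate on oxygen, which is the established way to triisopropylsilyl ynol ethers.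

Step 5
Reactants: 7 {[2,6-bis(benzyloxy)-4-(methoxymethoxy)phenyl]ethynyloxy}tri(propan-2-yl)silane; 8 3-ethoxycyclobut-2-en-1-one (1.5 equiv)
Product: 13 2-[2,6-bis(benzyloxy)-4-(methoxymethoxy)phenyl]-5-ethoxy-3-[tri(propan-2-yl)silyloxy]phenol, via (1-ethoxyethenyl)ketene 9 (not isolated), via 4-(1-ethoxyethenyl)cyclobutenone adduct 10 (not isolated), via dienylketene 11 (not isolated), via cyclohexa-2,4-dienone 12 (not isolated)
Conditions: toluene (0.3 M), 80 °C, sealed tube, Ar
Reagents that add atoms: none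
Why: Four-electron electrocyclic opening of 8 gives (1-ethoxyethenyl)ketene 9, which undergoes [2+2] cycloaddition with the siloxyalkyne to cyclobutenone 10; this opens to dienylketene 11, closes by six-electron electrocyclization to dienone 12 and tautomerizes to phenol 13. The closest known reaction is the Danheiser benzannulation of cyclobutenones with triisopropylsilyloxyalkynes, which gives resorcinol monosilyl ethers. The two new skeletal bonds, C8–C8a and C6–C7, form in the [2+2] step, and ring A of unit 1 closes in the six-electron electrocyclization that re-forms the C4a–C8a bond broken in the first opening. No stereocentre is created, since the sp3 carbons of 10 and 12 are transient. The selectivity needed is the regiochemistry of the ketene–alkyne cycloaddition: oxygen donation makes the aryl-bearing alkyne carbon nucleophilic, so it bonds to the ketene carbonyl carbon, which places the aryl group between the new hydroxyl (future O1) and the silyl ether (O7) and leaves the ethyl ether at C5. The temperature stays below that of the silyl 1,3-shift of siloxyalkynes, and the flanked phenol should resist acylation by excess ketene.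

Step 6
Reactants: 13 2-[2,6-bis(benzyloxy)-4-(methoxymethoxy)phenyl]-5-ethoxy-3-[tri(propan-2-yl)silyloxy]phenol
Product: 14 3-[2,6-bis(benzyloxy)-4-(methoxymethoxy)phenyl]-6-ethoxy-2-hydroxy-4-[tri(propan-2-yl)silyloxy]benzaldehyde
Conditions: MgCl2, Et3N, (CH2O)n, THF, reflux
Reagents that add atoms: paraformaldehyde (formaldehyde), C=O
Why: Casnati–Skattebøl ortho-formylation, in which the magnesium phenoxide delivers formaldehyde through a chelate only to the free ortho carbon C4a (C8 is substituted and C6 is para), and a second formaldehyde oxidizes the benzylic alkoxide by hydride transfer.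

Step 7
Reactants: 14 3-[2,6-bis(benzyloxy)-4-(methoxymethoxy)phenyl]-6-ethoxy-2-hydroxy-4-[tri(propan-2-yl)silyloxy]benzaldehyde; 15 1-ethynyl-4-methoxybenzene (4-ethynylanisole, 3 equiv)
Product: 17 2-[2,6-bis(benzyloxy)-4-(methoxymethoxy)phenyl]-5-ethoxy-6-[1-hydroxy-3-(4-methoxyphenyl)prop-2-yn-1-yl]-3-[tri(propan-2-yl)silyloxy]phenol (racemic), via lithium (4-methoxyphenyl)ethynide 16 (not isolated)
Conditions: n-BuLi (2.9 equiv), THF, −78 °C; then 14, −78 → 0 °C; NH4Cl (aq)
Reagents that add atoms: none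
Why: 1,2-addition of a lithium acetylide to a salicylaldehyde, in which one equivalent forms the phenoxide and the excess adds to the aldehyde; the new carbinol centre is formed without control because the next step removes it.

Step 8
Reactants: 17 2-[2,6-bis(benzyloxy)-4-(methoxymethoxy)phenyl]-5-ethoxy-6-[1-hydroxy-3-(4-methoxyphenyl)prop-2-yn-1-yl]-3-[tri(propan-2-yl)silyloxy]phenol
Product: 18 1-{3-[2,6-bis(benzyloxy)-4-(methoxymethoxy)phenyl]-6-ethoxy-2-hydroxy-4-[tri(propan-2-yl)silyloxy]phenyl}-3-(4-methoxyphenyl)prop-2-yn-1-one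
Conditions: MnO2 (activated, excess), CH2Cl2, rt
Reagents that add atoms: none
Why: MnO2 oxidation of a benzylic-propargylic alcohol is neutral and is routinely run with a free ortho phenol, giving the hydrogen-bonded o-hydroxyaryl ynone.

Step 9
Reactants: 18 1-{3-[2,6-bis(benzyloxy)-4-(methoxymethoxy)phenyl]-6-ethoxy-2-hydroxy-4-[tri(propan-2-yl)silyloxy]phenyl}-3-(4-methoxyphenyl)prop-2-yn-1-one
Product: 19 8-[2,6-bis(benzyloxy)-4-(methoxymethoxy)phenyl]-5-ethoxy-2-(4-methoxyphenyl)-7-[tri(propan-2-yl)silyloxy]-4H-chromen-4-one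
Conditions: DMAP (20 mol %), DMF, rt
Reagents that add atoms: none
Why: Amine-catalysed 6-endo oxa-Michael cyclization of an o-hydroxyaryl ynone, in which DMAP adds to the ynone and the phenoxide displaces it at the β-carbon, favouring the chromen-4-one (ring C of unit 1) over the 5-exo aurone under conditions that spare the aryl silyl ether.

Step 10
Reactants: 19 8-[2,6-bis(benzyloxy)-4-(methoxymethoxy)phenyl]-5-ethoxy-2-(4-methoxyphenyl)-7-[tri(propan-2-yl)silyloxy]-4H-chromen-4-one
Product: 20 8-[2,6-bis(benzyloxy)-4-hydroxyphenyl]-5-ethoxy-2-(4-methoxyphenyl)-7-[tri(propan-2-yl)silyloxy]-4H-chromen-4-one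
Conditions: HCl (3 M aq), MeOH/THF, 40 °C
Reagents that add atoms: none
Why: Acid-catalysed acetal exchange removes the MOM group, while the hindered aryl triisopropylsilyl ether, which is far more stable to acid than to base, and the benzyl and ethyl ethers are expected to persist.

Step 11
Reactants: 20 8-[2,6-bis(benzyloxy)-4-hydroxyphenyl]-5-ethoxy-2-(4-methoxyphenyl)-7-[tri(propan-2-yl)silyloxy]-4H-chromen-4-one
Product: 21 2,4-bis(benzyloxy)-3-{5-ethoxy-2-(4-methoxyphenyl)-4-oxo-7-[tri(propan-2-yl)silyloxy]-4H-chromen-8-yl}-6-hydroxybenzaldehyde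
Conditions: MgCl2, Et3N, (CH2O)n, THF, reflux
Reagents that add atoms: paraformaldehyde (formaldehyde), C=O
Why: Casnati–Skattebøl ortho-formylation again, where the two ortho carbons of the only free phenol are equivalent and its para carbon carries the biaryl bond, while C6 of unit 1 stays untouched because O7 is still silylated.

Step 12
Reactants: 21 2,4-bis(benzyloxy)-3-{5-ethoxy-2-(4-methoxyphenyl)-4-oxo-7-[tri(propan-2-yl)silyloxy]-4H-chromen-8-yl}-6-hydroxybenzaldehyde; 22 1-(benzyloxy)-4-ethynylbenzene (3 equiv)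
Product: 24 8-{2,6-bis(benzyloxy)-3-[3-(4-(benzyloxy)phenyl)-1-hydroxyprop-2-yn-1-yl]-4-hydroxyphenyl}-5-ethoxy-2-(4-methoxyphenyl)-7-[tri(propan-2-yl)silyloxy]-4H-chromen-4-one (mixture of diastereomers), via lithium [4-(benzyloxy)phenyl]ethynide 23 (not isolated)
Conditions: n-BuLi (2.9 equiv), THF, −78 °C; then 21, −78 → −20 °C; NH4Cl (aq)
Reagents that add atoms: none
Why: 1,2-addition of a lithium acetylide, expected to be chemoselective at low temperature because an aldehyde is more electrophilic than the vinylogous-ester carbonyl of the chromenone, which is further shielded by the peri ethoxy group; the carbinol centre is again removed in the next step.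

Step 13
Reactants: 24 8-{2,6-bis(benzyloxy)-3-[3-(4-(benzyloxy)phenyl)-1-hydroxyprop-2-yn-1-yl]-4-hydroxyphenyl}-5-ethoxy-2-(4-methoxyphenyl)-7-[tri(propan-2-yl)silyloxy]-4H-chromen-4-one
Product: 25 8-{2,6-bis(benzyloxy)-3-[3-(4-(benzyloxy)phenyl)prop-2-ynoyl]-4-hydroxyphenyl}-5-ethoxy-2-(4-methoxyphenyl)-7-[tri(propan-2-yl)silyloxy]-4H-chromen-4-one
Conditions: MnO2 (activated, excess), CH2Cl2, rt
Reagents that add atoms: none
Why: MnO2 oxidation of the benzylic-propargylic alcohol as in step 8, converging both diastereomers on one ynone.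

Step 14
Reactants: 25 8-{2,6-bis(benzyloxy)-3-[3-(4-(benzyloxy)phenyl)prop-2-ynoyl]-4-hydroxyphenyl}-5-ethoxy-2-(4-methoxyphenyl)-7-[tri(propan-2-yl)silyloxy]-4H-chromen-4-one
Product: 26 5,7-bis(benzyloxy)-2-[4-(benzyloxy)phenyl]-6-{5-ethoxy-2-(4-methoxyphenyl)-4-oxo-7-[tri(propan-2-yl)silyloxy]-4H-chromen-8-yl}-4H-chromen-4-one
Conditions: DMAP (20 mol %), DMF, rt
Reagents that add atoms: none
Why: DMAP-catalysed 6-endo oxa-Michael cyclization as in step 9, in which the only free hydroxyl is the one para to the biaryl bond, so ring C of unit 2 can only close to the 6''-linked flavone.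

Step 15
Reactants: 26 5,7-bis(benzyloxy)-2-[4-(benzyloxy)phenyl]-6-{5-ethoxy-2-(4-methoxyphenyl)-4-oxo-7-[tri(propan-2-yl)silyloxy]-4H-chromen-8-yl}-4H-chromen-4-one
Product: 27 5,7-bis(benzyloxy)-2-[4-(benzyloxy)phenyl]-6-[5-ethoxy-7-hydroxy-2-(4-methoxyphenyl)-4-oxo-4H-chromen-8-yl]-4H-chromen-4-one
Conditions: (n-Bu)4NF, AcOH, THF, 0 °C → rt
Reagents that add atoms: none
Why: Fluoride-driven cleavage of the aryl silyl ether, buffered with acetic acid so that the flavone rings see no strong base.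

Step 16
Reactants: 27 5,7-bis(benzyloxy)-2-[4-(benzyloxy)phenyl]-6-[5-ethoxy-7-hydroxy-2-(4-methoxyphenyl)-4-oxo-4H-chromen-8-yl]-4H-chromen-4-one
Product: 28 5,7-dihydroxy-8-[5,7-dihydroxy-2-(4-hydroxyphenyl)-4-oxo-4H-chromen-6-yl]-2-(4-methoxyphenyl)-4H-chromen-4-one (CNP0310322.0)
Conditions: BCl3 (excess), C6HMe5, CH2Cl2, −78 °C → rt; MeOH
Reagents that add atoms: none
Why: Lewis-acid ether cleavage in which BCl3 with pentamethylbenzene as cation scavenger removes the three benzyl groups, chelation of boron between the C4 carbonyl and O5 activates the peri ethyl ether for dealkylation by chloride, and the unchelated 4'-methyl ether is left intact.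

**Compound list**
1 | 2,4,6-trihydroxybenzaldehyde | O=Cc1c(O)cc(O)cc1O | starting material
2 | 2,6-dihydroxy-4-(methoxymethoxy)benzaldehyde | COCOc1cc(O)c(C=O)c(O)c1 | intermediate
3 | 2,6-bis(benzyloxy)-4-(methoxymethoxy)benzaldehyde | COCOc1cc(OCc2ccccc2)c(C=O)c(OCc2ccccc2)c1 | intermediate
4 | 1,3-bis(benzyloxy)-2-(2,2-dibromoethenyl)-5-(methoxymethoxy)benzene | COCOc1cc(OCc2ccccc2)c(C=C(Br)Br)c(OCc2ccccc2)c1 | intermediate
5 | lithium [2,6-bis(benzyloxy)-4-(methoxymethoxy)phenyl]ethynide | [Li+].[C-]#Cc1c(OCc2ccccc2)cc(OCOC)cc1OCc1ccccc1 | intermediate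
6 | lithium 2-[2,6-bis(benzyloxy)-4-(methoxymethoxy)phenyl]ethynolate | [Li+].[O-]C#Cc1c(OCc2ccccc2)cc(OCOC)cc1OCc1ccccc1 | intermediate
7 | {[2,6-bis(benzyloxy)-4-(methoxymethoxy)phenyl]ethynyloxy}tri(propan-2-yl)silane | CC(C)[Si](OC#Cc1c(OCc2ccccc2)cc(OCOC)cc1OCc1ccccc1)(C(C)C)C(C)C | intermediate
8 | 3-ethoxycyclobut-2-en-1-one | CCOC1=CC(=O)C1 | starting material
9 | 3-ethoxybuta-1,3-dien-1-one, (1-ethoxyethenyl)ketene | CCOC(=C)C=C=O | intermediate
10 | 2-[2,6-bis(benzyloxy)-4-(methoxymethoxy)phenyl]-4-(1-ethoxyethenyl)-3-[tri(propan-2-yl)silyloxy]cyclobut-2-en-1-one (racemic) | CCOC(=C)C1C(=O)C(c2c(OCc3ccccc3)cc(OCOC)cc2OCc2ccccc2)=C1O[Si](C(C)C)(C(C)C)C(C)C | intermediate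
11 | (3E)-2-[2,6-bis(benzyloxy)-4-(methoxymethoxy)phenyl]-5-ethoxy-3-[tri(propan-2-yl)silyloxy]hexa-1,3,5-trien-1-one | O=C=C(c1c(OCc2ccccc2)cc(OCOC)cc1OCc1ccccc1)/C(O[Si](C(C)C)(C(C)C)C(C)C)=C\C(=C)OCC | intermediate
12 | 2-[2,6-bis(benzyloxy)-4-(methoxymethoxy)phenyl]-5-ethoxy-3-[tri(propan-2-yl)silyloxy]cyclohexa-2,4-dien-1-one | CCOC1=CC(O[Si](C(C)C)(C(C)C)C(C)C)=C(c2c(OCc3ccccc3)cc(OCOC)cc2OCc2ccccc2)C(=O)C1 | intermediate
13 | 2-[2,6-bis(benzyloxy)-4-(methoxymethoxy)phenyl]-5-ethoxy-3-[tri(propan-2-yl)silyloxy]phenol | CCOc1cc(O)c(-c2c(OCc3ccccc3)cc(OCOC)cc2OCc2ccccc2)c(O[Si](C(C)C)(C(C)C)C(C)C)c1 | intermediate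
14 | 3-[2,6-bis(benzyloxy)-4-(methoxymethoxy)phenyl]-6-ethoxy-2-hydroxy-4-[tri(propan-2-yl)silyloxy]benzaldehyde | CCOc1cc(O[Si](C(C)C)(C(C)C)C(C)C)c(-c2c(OCc3ccccc3)cc(OCOC)cc2OCc2ccccc2)c(O)c1C=O | intermediate
15 | 1-ethynyl-4-methoxybenzene (4-ethynylanisole) | C#Cc1ccc(OC)cc1 | starting material
16 | lithium (4-methoxyphenyl)ethynide | [Li+].[C-]#Cc1ccc(OC)cc1 | intermediate
17 | 2-[2,6-bis(benzyloxy)-4-(methoxymethoxy)phenyl]-5-ethoxy-6-[1-hydroxy-3-(4-methoxyphenyl)prop-2-yn-1-yl]-3-[tri(propan-2-yl)silyloxy]phenol (racemic) | CCOc1cc(O[Si](C(C)C)(C(C)C)C(C)C)c(-c2c(OCc3ccccc3)cc(OCOC)cc2OCc2ccccc2)c(O)c1C(O)C#Cc1ccc(OC)cc1 | intermediate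
18 | 1-{3-[2,6-bis(benzyloxy)-4-(methoxymethoxy)phenyl]-6-ethoxy-2-hydroxy-4-[tri(propan-2-yl)silyloxy]phenyl}-3-(4-methoxyphenyl)prop-2-yn-1-one | CCOc1cc(O[Si](C(C)C)(C(C)C)C(C)C)c(-c2c(OCc3ccccc3)cc(OCOC)cc2OCc2ccccc2)c(O)c1C(=O)C#Cc1ccc(OC)cc1 | intermediate
19 | 8-[2,6-bis(benzyloxy)-4-(methoxymethoxy)phenyl]-5-ethoxy-2-(4-methoxyphenyl)-7-[tri(propan-2-yl)silyloxy]-4H-chromen-4-one | CCOc1cc(O[Si](C(C)C)(C(C)C)C(C)C)c(-c2c(OCc3ccccc3)cc(OCOC)cc2OCc2ccccc2)c2oc(-c3ccc(OC)cc3)cc(=O)c12 | intermediate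
20 | 8-[2,6-bis(benzyloxy)-4-hydroxyphenyl]-5-ethoxy-2-(4-methoxyphenyl)-7-[tri(propan-2-yl)silyloxy]-4H-chromen-4-one | CCOc1cc(O[Si](C(C)C)(C(C)C)C(C)C)c(-c2c(OCc3ccccc3)cc(O)cc2OCc2ccccc2)c2oc(-c3ccc(OC)cc3)cc(=O)c12 | intermediate
21 | 2,4-bis(benzyloxy)-3-{5-ethoxy-2-(4-methoxyphenyl)-4-oxo-7-[tri(propan-2-yl)silyloxy]-4H-chromen-8-yl}-6-hydroxybenzaldehyde (racemic about the biaryl axis) | CCOc1cc(O[Si](C(C)C)(C(C)C)C(C)C)c(-c2c(OCc3ccccc3)cc(O)c(C=O)c2OCc2ccccc2)c2oc(-c3ccc(OC)cc3)cc(=O)c12 | intermediate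
22 | 1-(benzyloxy)-4-ethynylbenzene | C#Cc1ccc(OCc2ccccc2)cc1 | starting material
23 | lithium [4-(benzyloxy)phenyl]ethynide | [Li+].[C-]#Cc1ccc(OCc2ccccc2)cc1 | intermediate
24 | 8-{2,6-bis(benzyloxy)-3-[3-(4-(benzyloxy)phenyl)-1-hydroxyprop-2-yn-1-yl]-4-hydroxyphenyl}-5-ethoxy-2-(4-methoxyphenyl)-7-[tri(propan-2-yl)silyloxy]-4H-chromen-4-one (mixture of diastereomers) | CCOc1cc(O[Si](C(C)C)(C(C)C)C(C)C)c(-c2c(OCc3ccccc3)cc(O)c(C(O)C#Cc3ccc(OCc4ccccc4)cc3)c2OCc2ccccc2)c2oc(-c3ccc(OC)cc3)cc(=O)c12 | intermediate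
25 | 8-{2,6-bis(benzyloxy)-3-[3-(4-(benzyloxy)phenyl)prop-2-ynoyl]-4-hydroxyphenyl}-5-ethoxy-2-(4-methoxyphenyl)-7-[tri(propan-2-yl)silyloxy]-4H-chromen-4-one | CCOc1cc(O[Si](C(C)C)(C(C)C)C(C)C)c(-c2c(OCc3ccccc3)cc(O)c(C(=O)C#Cc3ccc(OCc4ccccc4)cc3)c2OCc2ccccc2)c2oc(-c3ccc(OC)cc3)cc(=O)c12 | intermediate
26 | 5,7-bis(benzyloxy)-2-[4-(benzyloxy)phenyl]-6-{5-ethoxy-2-(4-methoxyphenyl)-4-oxo-7-[tri(propan-2-yl)silyloxy]-4H-chromen-8-yl}-4H-chromen-4-one | CCOc1cc(O[Si](C(C)C)(C(C)C)C(C)C)c(-c2c(OCc3ccccc3)cc3oc(-c4ccc(OCc5ccccc5)cc4)cc(=O)c3c2OCc2ccccc2)c2oc(-c3ccc(OC)cc3)cc(=O)c12 | intermediate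
27 | 5,7-bis(benzyloxy)-2-[4-(benzyloxy)phenyl]-6-[5-ethoxy-7-hydroxy-2-(4-methoxyphenyl)-4-oxo-4H-chromen-8-yl]-4H-chromen-4-one | CCOc1cc(O)c(-c2c(OCc3ccccc3)cc3oc(-c4ccc(OCc5ccccc5)cc4)cc(=O)c3c2OCc2ccccc2)c2oc(-c3ccc(OC)cc3)cc(=O)c12 | intermediate
28 | 5,7-dihydroxy-8-[5,7-dihydroxy-2-(4-hydroxyphenyl)-4-oxo-4H-chromen-6-yl]-2-(4-methoxyphenyl)-4H-chromen-4-one (CNP0310322.0) | COc1ccc(-c2cc(=O)c3c(O)cc(O)c(-c4c(O)cc5oc(-c6ccc(O)cc6)cc(=O)c5c4O)c3o2)cc1 | target

**Count**
Total steps: 16. Longest linear sequence: 16 steps, from 1 to 28; 8, 15 and 22 enter as purchased reagents.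

**Steps most likely to fail**

Step 5 (benzannulation). At the temperature needed to open 8, the siloxyalkyne may isomerize by silyl 1,3-shift to a silylketene, or the vinylketene may oligomerize faster than the hindered alkyne captures it. The fallback sets out from 7 and makes ketene 9 in the cold from a different precursor.
- Ethyl (2E)-3-ethoxybut-2-enoate is saponified (NaOH, then acid) to (2E)-3-ethoxybut-2-enoic acid F1.
- (COCl)2 converts F1 into (2E)-3-ethoxybut-2-enoyl chloride F2.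
- F2 is added slowly to 7 and Et3N in CH2Cl2 at 0 °C. 1,4-Dehydrochlorination through the γ-methyl group gives 9, and the cold [2+2] cycloaddition should give cyclobutenone 10.
- With no free siloxyalkyne left, 10 is heated alone in toluene at 80 °C and should pass through 11 and 12 to phenol 13, where the route is rejoined.

Step 4 (siloxyalkyne). Oxygen transfer from the peroxide to the acetylide may be incomplete, with protonation back to the terminal alkyne, or the electron-rich silyl ynol ether may hydrolyse during isolation. The fallback is a Kowalski ester homologation, which reaches the ynolate by rearrangement and not by oxidation. It sets out from aldehyde 3.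
- Pinnick oxidation (NaClO2, NaH2PO4, 2-methylbut-2-ene, t-BuOH/H2O) should give 2,6-bis(benzyloxy)-4-(methoxymethoxy)benzoic acid F3.
- MeI and K2CO3 in DMF give methyl 2,6-bis(benzyloxy)-4-(methoxymethoxy)benzoate F4.
- LiCHBr2 (from CH2Br2 and lithium 2,2,6,6-tetramethylpiperidide, THF, −78 °C) adds to the ester, and n-BuLi then triggers bromine–lithium exchange and a 1,2-aryl shift to ynolate 6.
- i-Pr3SiOSO2CF3 silylates 6 to 7, where the route is rejoined.

Step 12 (second acetylide addition). The acetylide may attack the finished chromenone of unit 1 at C4 or C2 in competition with the deactivated, doubly ortho-oxygenated phenoxide aldehyde, or conversion may stall. The fallback avoids organolithium reagents once a flavone is present. It sets out from phenol 20 and replaces steps 11 to 14.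
- Mono-iodination ortho to the free hydroxyl (N-iodosuccinimide, 1.0 equiv, CH2Cl2, −20 °C) should give 8-[2,6-bis(benzyloxy)-4-hydroxy-3-iodophenyl]-5-ethoxy-2-(4-methoxyphenyl)-7-[tri(propan-2-yl)silyloxy]-4H-chromen-4-one F5. The free phenol ring is the most nucleophilic ring present.
- Carbonylative Sonogashira annulation of F5 with 22 (PdCl2(PPh3)2 cat., CO 1 atm, Et2NH, DMF, 60 °C) follows. After oxidative addition to zerovalent palladium and CO insertion, the acylpalladium couples with the alkyne to ynone 25.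
- The secondary amine closes 25 in the same flask, through its enaminone, to bis-flavone 26, where the route is rejoined.

**Further compounds**
F1 | step 5 | (2E)-3-ethoxybut-2-enoic acid | CCO/C(C)=C/C(=O)O
F2 | step 5 | (2E)-3-ethoxybut-2-enoyl chloride | CCO/C(C)=C/C(=O)Cl
F3 | step 4 | 2,6-bis(benzyloxy)-4-(methoxymethoxy)benzoic acid | COCOc1cc(OCc2ccccc2)c(C(=O)O)c(OCc2ccccc2)c1
F4 | step 4 | methyl 2,6-bis(benzyloxy)-4-(methoxymethoxy)benzoate | COCOc1cc(OCc2ccccc2)c(C(=O)OC)c(OCc2ccccc2)c1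
F5 | step 12 | 8-[2,6-bis(benzyloxy)-4-hydroxy-3-iodophenyl]-5-ethoxy-2-(4-methoxyphenyl)-7-[tri(propan-2-yl)silyloxy]-4H-chromen-4-one | CCOc1cc(O[Si](C(C)C)(C(C)C)C(C)C)c(-c2c(OCc3ccccc3)cc(O)c(I)c2OCc2ccccc2)c2oc(-c3ccc(OC)cc3)cc(=O)c12
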